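**Retrosynthetic overview** (target numbered as a furo[3,2-b]pyran-5-one: O1, C2, C3, C3a, O4, C5(=O), C6, C7, C7a; ring A = pyranone, ring B = oxolane; side chain C1′–C5′)
- Side chain last: C3′–OH from a C3′ ketone (CBS reduction); C1′=C2′ by Wittig reaction of a C2 aldehyde with a lactate-derived acyl ylide; the C4′ benzoate by Mitsunobu inversion of (S)-lactate.
- Key disconnection: ring A is cut at C6=C7 and at O4–C3a, giving an oxolane with a vinyl group on C7a and a triflate on C3a (C3a epimeric to the target) plus an acrylate salt. Forward: SN2 inversion by the carboxylate, then ring-closing metathesis, in one flask.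
- Enabling feature: on ring B all four substituents (C2, C3, C3a, C7a) are cis, so O4 on C3a is cis to C7 on C7a. In the C3a epimer the leaving group is therefore trans to everything: the carboxylate enters from the face of the C7a vinyl group, neither H3 nor H7a is anti to the leaving group, and the acrylate lands 1,2-cis to the vinyl group, set up for a six-membered ring.
- Ring order: ring B is bought (2,5-anhydro-D-glucitol: C2, C3, C7a correct, C3a inverted, all six carbons kept). A temporary 1,3-dioxane (acetonide over O3 and the C2 CH2O, the only cis pair) is formed first and tells the two secondary hydroxyls apart. Ring A is closed in the key step, then the dioxane is removed.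

Key step: step 5

Assumption: 2,5-anhydro-D-glucitol (1) is taken as a purchased material; it is otherwise reachable from D-mannitol by 1,6-dibenzoylation, acid-catalysed cyclodehydration and debenzoylation.

**Step 1**
Reactants: 1 2,5-anhydro-D-glucitol
Product: 2 2,5-anhydro-1,3-O-isopropylidene-D-glucitol
Conditions: Me2C(OMe)2, TsOH·H2O (cat.), DMF, rt; Et3N quench
Reagents that add atoms: 2,2-dimethoxypropane, COC(C)(C)OC
Why: Acid-catalysed transacetalisation under thermodynamic control should give only the 1,3-dioxane across the C1 and C3 hydroxyls (glucitol numbering), the one pair that is cis on the oxolane ring, whereas the trans-3,4-diol and the trans O4/C6 pair cannot be bridged without strain; no stereocentre is touched.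

**Step 2**
Reactants: 2 2,5-anhydro-1,3-O-isopropylidene-D-glucitol
Product: 3 2,5-anhydro-4,6-O-isopropylidene-aldehydo-L-gulose (the C6 aldehyde of 2; secondary OH free)
Conditions: TEMPO (10 mol %), PhI(OAc)2, CH2Cl2, rt
Reagents that add atoms: none
Why: Oxoammonium (TEMPO) oxidation with PhI(OAc)2 as terminal oxidant oxidises the unhindered primary alcohol much faster than the secondary one, stops at the aldehyde and is non-basic, so the α-alkoxy stereocentre should survive.

**Step 3**
Reactants: 3 2,5-anhydro-4,6-O-isopropylidene-aldehydo-L-gulose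
Product: 4 3,6-anhydro-1,2-dideoxy-5,7-O-isopropylidene-L-gulo-hept-1-enitol (oxolane with vinyl and dioxane-fused CH2O cis; free OH trans to the vinyl group)
Conditions: Ph3PCH3Br, KOtBu, THF, −78 to 0 °C
Reagents that add atoms: methyltriphenylphosphonium bromide, C[P+](c1ccccc1)(c1ccccc1)c1ccccc1.[Br-]
Why: Wittig methylenation with an excess of the non-stabilised ylide at low temperature should convert the aldehyde into the terminal alkene (the free hydroxyl is only reversibly deprotonated) without creating a stereocentre.

**Step 4**
Reactants: 4 vinyl alcohol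
Product: 5 the 4-O-trifluoromethanesulfonate of 4
Conditions: Tf2O, pyridine, CH2Cl2, −20 °C; used directly
Reagents that add atoms: trifluoromethanesulfonic anhydride, O=S(=O)(OS(=O)(=O)C(F)(F)F)C(F)(F)F
Why: O-Sulfonylation with Tf2O/pyridine breaks only the O–H bond, so configuration at carbon is retained, and the two β-oxygens should make the secondary triflate stable enough for direct use.

**Step 5**
Reactants: 5 triflate; 6 potassium acrylate
Product: 8 tricyclic lactone acetonide (isopropylidene acetal of 9 across O3 and the C2 CH2O), via inverted acrylate ester 7 (not isolated)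
Conditions: 6 (1.3 equiv), 18-crown-6, BHT, toluene, 40 °C; then second-generation Hoveyda–Grubbs catalyst RuCl2(=CH-C6H4-2-OiPr)(H2IMes) (5 mol %; H2IMes = 1,3-dimesitylimidazolidin-2-ylidene), 5 mM, 80 °C, same flask
Reagents that add atoms: none
Why: The carboxylate oxygen of 6 displaces the triflate of 5 from the face opposite to the leaving group (SN2, Walden inversion), which makes the O4–C3a bond and gives acrylate 7; the ruthenium carbene then forms on the terminal vinyl group and closes onto the acrylate C=C with loss of ethylene, which makes C6=C7. The closest known reaction types are the inversion of secondary carbohydrate triflates by crown-ether-activated alkali carboxylates and the ring-closing metathesis of acrylates of homoallylic alcohols to 5,6-dihydro-2H-pyran-2-ones with second-generation ruthenium catalysts. One ring is closed, the six-membered lactone ring A, by ring-closing metathesis of two terminal alkenes; the ring alkene is necessarily Z and the A/B fusion necessarily cis. The one new stereocentre, C3a, is set by the stereospecific backside attack, so it follows from the C4 carbinol of D-glucitol, while C2, C3 and C7a are carried through unchanged. Substitution must beat elimination and ionisation with acetal-oxygen participation: both neighbouring hydrogens (future H3 and H7a) are syn to the triflate on the five-membered ring, so no anti-periplanar E2 path exists, and a naked carboxylate in a non-ionising solvent favours direct displacement. Ring closure must beat cross-metathesis, which the cis-1,2 placement of acrylate and vinyl group and high dilution should secure.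

**Step 6**
Reactants: 8 tricyclic lactone acetonide
Product: 9 (2S,3R,3aR,7aR)-3-hydroxy-2-(hydroxymethyl)-2,3,3a,7a-tetrahydro-5H-furo[3,2-b]pyran-5-one
Conditions: AcOH/H2O 4:1, 40 °C
Reagents that add atoms: none
Why: Mild aqueous acid should hydrolyse the isopropylidene acetal (acetal hydrolysis) and leave the unsaturated lactone and all stereocentres untouched.

**Step 7**
Reactants: 9 diol lactone
Product: 10 (2R,3S,3aR,7aR)-3-hydroxy-5-oxo-2,3,3a,7a-tetrahydro-5H-furo[3,2-b]pyran-2-carbaldehyde (same all-cis geometry as 9; descriptors change by priority only)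
Conditions: TEMPO (10 mol %), PhI(OAc)2, CH2Cl2/MeCN, rt; used crude
Reagents that add atoms: none
Why: The same TEMPO/PhI(OAc)2 oxidation should take the primary alcohol to the aldehyde in the presence of the secondary C3 hydroxyl under non-basic conditions, which protects C2 from epimerisation and the lactone from opening.

**Step 8**
Reactants: 11 benzyl (S)-lactate; 12 benzoic acid
Product: 13 benzyl (R)-2-(benzoyloxy)propanoate
Conditions: PPh3, DIAD, THF, 0 °C to rt
Reagents that add atoms: none
Why: Mitsunobu esterification proceeds by SN2 displacement of the alkoxyphosphonium ion by benzoate, so the (S)-lactate carbinol is inverted to the R benzoate that becomes C4′.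

**Step 9**
Reactants: 13 benzyl (R)-2-(benzoyloxy)propanoate
Product: 14 (R)-2-(benzoyloxy)propanoic acid
Conditions: H2 (1 atm), Pd/C (palladium on carbon, 10 wt %), EtOAc, rt
Reagents that add atoms: none
Why: Hydrogenolysis of the benzyl ester over palladium on carbon should leave the benzoate and the stereocentre untouched.

**Step 10**
Reactants: 14 (R)-2-(benzoyloxy)propanoic acid
Product: 16 (R)-3-oxo-4-(triphenyl-λ5-phosphanylidene)butan-2-yl benzoate, via acid chloride 15 (not isolated)
Conditions: (COCl)2, DMF (cat.), CH2Cl2, 0 °C to rt, evaporate; then Ph3P=CH2 (2.1 equiv, from Ph3PCH3Br and NaN(SiMe3)2), THF, −78 °C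
Reagents that add atoms: methyltriphenylphosphonium bromide, C[P+](c1ccccc1)(c1ccccc1)c1ccccc1.[Br-]
Why: Oxalyl chloride/DMF gives acid chloride 15, which C-acylates methylenetriphenylphosphorane far faster than the benzoate does, and the second equivalent of ylide deprotonates the acylphosphonium salt (transylidation) to the stabilised acyl ylide; the low temperature should limit enolisation at the α-stereocentre.

**Step 11**
Reactants: 10 lactone aldehyde; 16 acyl ylide
Product: 17 (2R,4E)-5-[(2S,3R,3aR,7aR)-3-hydroxy-5-oxo-2,3,3a,7a-tetrahydro-5H-furo[3,2-b]pyran-2-yl]-3-oxopent-4-en-2-yl benzoate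
Conditions: CH2Cl2, rt to 40 °C
Reagents that add atoms: none
Why: Wittig olefination with a stabilised acyl ylide runs without base and should give the (E)-enone (reversible betaine/oxaphosphetane formation favours the trans product) without epimerising C2 or opening the lactone.

**Step 12**
Reactants: 17 enone
Product: 18 (2R,3S,4E)-3-hydroxy-5-[(2S,3R,3aR,7aR)-3-hydroxy-5-oxo-2,3,3a,7a-tetrahydro-5H-furo[3,2-b]pyran-2-yl]pent-4-en-2-yl benzoate (target)
Conditions: (S)-2-methyl-CBS-oxazaborolidine (0.5 equiv), BH3·SMe2, THF, −30 °C; MeOH quench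
Reagents that add atoms: none
Why: Corey–Bakshi–Shibata reduction: with the alkenyl group as the large substituent the (S)-oxazaborolidine should deliver hydride to the face that gives the 3′S alcohol (1,2-anti product), while borane at low temperature leaves the lactone, the benzoate and the electron-poor alkenes alone.

**Compound list**
1 | 2,5-anhydro-D-glucitol | OC[C@@H]1O[C@H](CO)[C@@H](O)[C@@H]1O | starting material
2 | 2,5-anhydro-1,3-O-isopropylidene-D-glucitol | CC1(C)OC[C@@H]2O[C@H](CO)[C@@H](O)[C@@H]2O1 | intermediate
3 | 2,5-anhydro-4,6-O-isopropylidene-aldehydo-L-gulose | CC1(C)OC[C@@H]2O[C@H](C=O)[C@@H](O)[C@@H]2O1 | intermediate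
4 | 3,6-anhydro-1,2-dideoxy-5,7-O-isopropylidene-L-gulo-hept-1-enitol | CC1(C)OC[C@@H]2O[C@H](C=C)[C@@H](O)[C@@H]2O1 | intermediate
5 | 4-O-trifluoromethanesulfonate of 4 | CC1(C)OC[C@@H]2O[C@H](C=C)[C@@H](OS(=O)(=O)C(F)(F)F)[C@@H]2O1 | intermediate
6 | potassium acrylate | C=CC(=O)[O-].[K+] | starting material
7 | 4-O-acryloyl-3,6-anhydro-1,2-dideoxy-5,7-O-isopropylidene-L-galacto-hept-1-enitol (C4 inverted, all-cis) | CC1(C)OC[C@@H]2O[C@H](C=C)[C@H](OC(=O)C=C)[C@@H]2O1 | intermediate (not isolated)
8 | tricyclic lactone acetonide (isopropylidene acetal of 9 across O3 and the C2 CH2O) | CC1(C)OC[C@@H]2O[C@@H]3C=CC(=O)O[C@@H]3[C@@H]2O1 | intermediate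
9 | (2S,3R,3aR,7aR)-3-hydroxy-2-(hydroxymethyl)-2,3,3a,7a-tetrahydro-5H-furo[3,2-b]pyran-5-one | OC[C@@H]1O[C@@H]2C=CC(=O)O[C@@H]2[C@@H]1O | intermediate
10 | (2R,3S,3aR,7aR)-3-hydroxy-5-oxo-2,3,3a,7a-tetrahydro-5H-furo[3,2-b]pyran-2-carbaldehyde | O=C[C@@H]1O[C@@H]2C=CC(=O)O[C@@H]2[C@@H]1O | intermediate
11 | benzyl (S)-lactate | C[C@H](O)C(=O)OCc1ccccc1 | starting material
12 | benzoic acid | OC(=O)c1ccccc1 | starting material
13 | benzyl (R)-2-(benzoyloxy)propanoate | C[C@@H](OC(=O)c1ccccc1)C(=O)OCc1ccccc1 | intermediate
14 | (R)-2-(benzoyloxy)propanoic acid | C[C@@H](OC(=O)c1ccccc1)C(=O)O | intermediate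
15 | (R)-2-(benzoyloxy)propanoyl chloride | C[C@@H](OC(=O)c1ccccc1)C(Cl)=O | intermediate (not isolated)
16 | (R)-3-oxo-4-(triphenyl-λ5-phosphanylidene)butan-2-yl benzoate | C[C@@H](OC(=O)c1ccccc1)C(=O)C=P(c1ccccc1)(c1ccccc1)c1ccccc1 | intermediate
17 | (2R,4E)-5-[(2S,3R,3aR,7aR)-3-hydroxy-5-oxo-2,3,3a,7a-tetrahydro-5H-furo[3,2-b]pyran-2-yl]-3-oxopent-4-en-2-yl benzoate | C[C@@H](OC(=O)c1ccccc1)C(=O)/C=C/[C@@H]1O[C@@H]2C=CC(=O)O[C@@H]2[C@@H]1O | intermediate
18 | (2R,3S,4E)-3-hydroxy-5-[(2S,3R,3aR,7aR)-3-hydroxy-5-oxo-2,3,3a,7a-tetrahydro-5H-furo[3,2-b]pyran-2-yl]pent-4-en-2-yl benzoate | C[C@@H](OC(=O)c1ccccc1)[C@@H](O)/C=C/[C@@H]1O[C@@H]2C=CC(=O)O[C@@H]2[C@@H]1O | target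

**Step count**
Total: 12 steps. Longest linear sequence: 9 steps (steps 1–7, 11, 12; 1 → 2 → 3 → 4 → 5 → 8 → 9 → 10 → 17 → 18).

**Steps most likely to fail**

Step 5. The backside attack is flanked by two cis substituents and may stall, or ionisation with participation of the acetal oxygen may give retention or acetal migration; residual carboxylate may also deactivate the ruthenium carbene, or cross-metathesis may compete with ring closure. The fallback sets out from 4 and returns at 8, replacing both the activation mode and the ring-closing reaction. Mitsunobu esterification of 4 with diethylphosphonoacetic acid (PPh3, DIAD) should give, with inversion, the phosphonoacetate ester F1, which can be purified. Ozonolysis of its vinyl group (O3, CH2Cl2, −78 °C; Me2S) gives the β-acyloxy aldehyde F2. Intramolecular Horner–Wadsworth–Emmons olefination under Masamune–Roush conditions (LiCl, iPr2NEt, MeCN) then closes ring A to 8.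

Step 3. The basic ylide may epimerise the α-alkoxy aldehyde, or the free β-alkoxide may trigger retro-aldol or elimination. The fallback sets out from 2 and returns at 4, with the hydroxyl masked throughout. Silylation of both hydroxyls (Et3SiCl, imidazole, DMF) gives the bis(triethylsilyl) ether F3. Swern oxidation ((COCl)2, DMSO, then Et3N) cleaves and oxidises only the primary silyl ether, giving the silyloxy aldehyde F4. Wittig methylenation gives the silyl-protected vinyl compound F5, and Bu4NF in THF frees 4.

Step 12. Hydride delivery may show poor facial selectivity on the fully assembled enone, and the benzoate may migrate to the new hydroxyl during work-up. The fallback sets out from 10 (core) and 15 (side chain) and arrives at 18, with C3′ set on a small fragment before the union. Non-basic Takai–Lombardo methylenation of 10 (Zn, CH2Br2, TiCl4) gives the vinyl lactone F6. Stille acylation of 15 with tributyl(vinyl)stannane (Pd(PPh3)4 cat.) gives the vinyl ketone F7. Its CBS reduction gives the allylic alcohol F8, whose diastereomers can be separated at this stage. Cross-metathesis of F6 with an excess of F8 (second-generation Hoveyda–Grubbs catalyst, CH2Cl2, 40 °C) should give 18 with the E alkene.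

**Further compounds**
F1 | step 5 | 4-O-(diethoxyphosphorylacetyl)-3,6-anhydro-1,2-dideoxy-5,7-O-isopropylidene-L-galacto-hept-1-enitol | CC1(C)OC[C@@H]2O[C@H](C=C)[C@H](OC(=O)CP(=O)(OCC)OCC)[C@@H]2O1
F2 | step 5 | aldehyde from ozonolysis of F1 (formyl group in place of vinyl) | CC1(C)OC[C@@H]2O[C@H](C=O)[C@H](OC(=O)CP(=O)(OCC)OCC)[C@@H]2O1
F3 | step 3 | 2,5-anhydro-1,3-O-isopropylidene-4,6-bis-O-(triethylsilyl)-D-glucitol | CC1(C)OC[C@@H]2O[C@H](CO[Si](CC)(CC)CC)[C@@H](O[Si](CC)(CC)CC)[C@@H]2O1
F4 | step 3 | 3-O-triethylsilyl ether of aldehyde 3 | CC1(C)OC[C@@H]2O[C@H](C=O)[C@@H](O[Si](CC)(CC)CC)[C@@H]2O1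
F5 | step 3 | 4-O-triethylsilyl ether of 4 | CC1(C)OC[C@@H]2O[C@H](C=C)[C@@H](O[Si](CC)(CC)CC)[C@@H]2O1
F6 | step 12 | (2S,3R,3aR,7aR)-3-hydroxy-2-vinyl-2,3,3a,7a-tetrahydro-5H-furo[3,2-b]pyran-5-one | C=C[C@@H]1O[C@@H]2C=CC(=O)O[C@@H]2[C@@H]1O
F7 | step 12 | (R)-3-oxopent-4-en-2-yl benzoate | C[C@@H](OC(=O)c1ccccc1)C(=O)C=C
F8 | step 12 | (2R,3S)-3-hydroxypent-4-en-2-yl benzoate | C[C@@H](OC(=O)c1ccccc1)[C@@H](O)C=C
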